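Numbering the chain C1 (CHBr) to C8 (CH2Cl), the anti-disposed C6 hydroxyl and C7 bromine correspond to anti addition across an (E)-C6=C7 alkene. Everything therefore rests on forming C6=C7 by an E-selective Wittig reaction that joins the complete C1–C6 halodienal, generated in the flask from its homoallylic alcohol, to a C7–C8 propionate ylide. One Sharpless epoxidation then sets C6 and C7 together, the hydroxymethyl becomes CH2Cl, and HBr opens the oxirane at tertiary C7 with inversion. The liberated C6 hydroxyl finally directs vanadium-catalysed epoxidation of the C3=C4 alkene, closing the trisubstituted oxirane ring.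

Key step: step 5

**Step 1**
Reactants: 1 pent-3-yn-1-ol
Product: 2 (E)-4-iodopent-3-en-1-ol
Conditions: Cp2Zr(H)Cl (2.5 equiv), THF, rt to 40 °C; then I2, 0 °C
Reagents that add atoms: iodine, II
Why: syn-hydrozirconation of the internal alkyne, with excess Zr–H equilibrating zirconium to the methyl-bearing carbon, followed by iododezirconation with retention, should give the vinyl iodide with methyl cis to the chain.

**Step 2**
Reactants: 2 (E)-4-iodopent-3-en-1-ol; 3 ethynyltrimethylsilane
Product: 4 (E)-4-methyl-6-(trimethylsilyl)hex-3-en-5-yn-1-ol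
Conditions: Pd(PPh3)2Cl2 (3 mol%), CuI (5 mol%), Et3N, THF, rt
Reagents that add atoms: none
Why: Sonogashira coupling of a vinyl iodide proceeds with retention of alkene geometry and tolerates the free alcohol.

**Step 3**
Reactants: 4 (E)-4-methyl-6-(trimethylsilyl)hex-3-en-5-yn-1-ol
Product: 5 (E)-6-bromo-4-methylhex-3-en-5-yn-1-ol
Conditions: NBS (1.1 equiv), AgNO3 (10 mol%), acetone, rt, dark
Reagents that add atoms: N-bromosuccinimide, O=C1CCC(=O)N1Br
Why: silver-catalysed bromodesilylation of an alkynylsilane gives the 1-bromoalkyne directly and is much faster than attack of NBS on the deactivated enyne alkene.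

**Step 4**
Reactants: 5 (E)-6-bromo-4-methylhex-3-en-5-yn-1-ol
Product: 6 (3E,5Z)-6-bromo-5-chloro-4-methylhexa-3,5-dien-1-ol
Conditions: LiCl (3 equiv), Pd(OAc)2 (5 mol%), AcOH, rt
Reagents that add atoms: lithium chloride, [Li+].[Cl-]
Why: Pd(II)-catalysed hydrochlorination of a 1-bromoalkyne (trans-chloropalladation, then protonolysis) is a net anti addition of H–Cl with chloride at the carbon remote from bromine, which should give the (Z)-1-bromo-2-chloroalkene with Br trans to the chain.

**Step 5**
Reactants: 6 (3E,5Z)-6-bromo-5-chloro-4-methylhexa-3,5-dien-1-ol; 7 ethyl 2-(triphenyl-λ5-phosphanylidene)propanoate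
Product: 9 ethyl (2E,5E,7Z)-8-bromo-7-chloro-2,6-dimethylocta-2,5,7-trienoate, via dienal 8 (not isolated)
Conditions: Dess–Martin periodinane (1.2 equiv), CH2Cl2, 0 °C; then 7 (1.5 equiv), 0 °C to rt
Reagents that add atoms: none
Why: Dess–Martin periodinane oxidises the primary alcohol to dienal 8, which is trapped at once by the ester-stabilised ylide through a [2+2] oxaphosphetane that collapses to the C6=C7 alkene and triphenylphosphine oxide. The closest known reaction type is the one-pot Dess–Martin oxidation/Wittig olefination of labile β,γ-unsaturated aldehydes with stabilised ylides. No ring is kept (the oxaphosphetane is transient) and no stereocentre is formed; the new stereo-element is the C6=C7 geometry, set E by the dipole-minimised late transition state of the α-methyl stabilised ylide, which places the ester trans to the C5 chain. The step needs E over Z selectivity and no migration of the C3=C4 bond into conjugation with the aldehyde; the neutral, salt-free ylide and the absence of any isolation of 8 should secure both. This E geometry is what the later epoxidation and anti opening translate into the (6R,7R) bromohydrin.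

**Step 6**
Reactants: 9 ethyl (2E,5E,7Z)-8-bromo-7-chloro-2,6-dimethylocta-2,5,7-trienoate
Product: 10 (2E,5E,7Z)-8-bromo-7-chloro-2,6-dimethylocta-2,5,7-trien-1-ol
Conditions: DIBAL-H (2.3 equiv), CH2Cl2, −78 °C; Rochelle salt work-up
Reagents that add atoms: none
Why: DIBAL-H reduces the enoate in 1,2-fashion to the allylic alcohol and leaves the vinyl halides and alkene geometries untouched.

**Step 7**
Reactants: 10 (2E,5E,7Z)-8-bromo-7-chloro-2,6-dimethylocta-2,5,7-trien-1-ol
Product: 11 [(2R,3R)-3-[(2E,4Z)-5-bromo-4-chloro-3-methylpenta-2,4-dien-1-yl]-2-methyloxiran-2-yl]methanol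
Conditions: Ti(OiPr)4 (10 mol%), D-(−)-diethyl tartrate (12 mol%), TBHP (2 equiv, decane), 4 Å MS, CH2Cl2, −20 °C
Reagents that add atoms: tert-butyl hydroperoxide, CC(C)(C)OO
Why: Sharpless asymmetric epoxidation acts only on the allylic-alcohol alkene and, with D-(−)-tartrate on this (E)-2-methyl-2-alkenol, should give the (2R,3R) epoxy alcohol, setting C6 and C7 in one catalytic event.

**Step 8**
Reactants: 11 [(2R,3R)-3-[(2E,4Z)-5-bromo-4-chloro-3-methylpenta-2,4-dien-1-yl]-2-methyloxiran-2-yl]methanol
Product: 12 (2S,3R)-3-[(2E,4Z)-5-bromo-4-chloro-3-methylpenta-2,4-dien-1-yl]-2-(chloromethyl)-2-methyloxirane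
Conditions: PPh3 (1.5 equiv), CCl4, 2,6-lutidine (0.1 equiv), 60 °C
Reagents that add atoms: tetrachloromethane, ClC(Cl)(Cl)Cl
Why: Appel chlorination displaces the glycidyl-type alkoxyphosphonium by SN2 at CH2 under neutral conditions, so the oxirane and both stereocentres are unchanged (the C7 descriptor changes only through priorities).

**Step 9**
Reactants: 12 (2S,3R)-3-[(2E,4Z)-5-bromo-4-chloro-3-methylpenta-2,4-dien-1-yl]-2-(chloromethyl)-2-methyloxirane
Product: 13 (2R,3R,5E,7Z)-2,8-dibromo-1,7-dichloro-2,6-dimethylocta-5,7-dien-3-ol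
Conditions: anhydrous HBr (1.05 equiv, CH2Cl2 solution), CH2Cl2, −78 to −40 °C
Reagents that add atoms: hydrogen bromide, Br
Why: acid-mediated halogenolysis of a 2,2,3-trisubstituted oxirane is a borderline SN2 opening at the tertiary carbon with inversion, so bromide should enter at C7 anti to the C6–O bond and the E-derived trans-epoxide should give the anti (6R,7R) bromohydrin, although the chloromethyl group weakens the usual tertiary preference.

**Step 10**
Reactants: 13 (2R,3R,5E,7Z)-2,8-dibromo-1,7-dichloro-2,6-dimethylocta-5,7-dien-3-ol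
Product: 14 (2R,3R)-3-bromo-1-[(2S,3R)-3-[(Z)-2-bromo-1-chloroethenyl]-3-methyloxiran-2-yl]-4-chloro-3-methylbutan-2-ol
Conditions: VO(acac)2 (5 mol%), TBHP (1.5 equiv, decane), CH2Cl2, 0 °C to rt
Reagents that add atoms: tert-butyl hydroperoxide, CC(C)(C)OO
Why: hydroxyl-directed vanadium-catalysed epoxidation of the homoallylic alcohol, through a chair-like vanadate transition state with the bulky C7 group equatorial and a C5–H eclipsing the alkene to avoid A(1,3) strain with the C3 methyl, should deliver oxygen to one face of C3=C4 and set C4 (S) and C3 (R) together, while the electron-poor C1=C2 dihaloalkene stays inert.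

**Compound list**
1 | pent-3-yn-1-ol | CC#CCCO | starting material
2 | (E)-4-iodopent-3-en-1-ol | OCC/C=C(C)/I | intermediate
3 | ethynyltrimethylsilane | C#C[Si](C)(C)C | starting material
4 | (E)-4-methyl-6-(trimethylsilyl)hex-3-en-5-yn-1-ol | OCC/C=C(C)/C#C[Si](C)(C)C | intermediate
5 | (E)-6-bromo-4-methylhex-3-en-5-yn-1-ol | OCC/C=C(C)/C#CBr | intermediate
6 | (3E,5Z)-6-bromo-5-chloro-4-methylhexa-3,5-dien-1-ol | OCC/C=C(C)/C(Cl)=C/Br | intermediate
7 | ethyl 2-(triphenyl-λ5-phosphanylidene)propanoate | CCOC(=O)C(C)=P(c1ccccc1)(c1ccccc1)c1ccccc1 | starting material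
8 | (3E,5Z)-6-bromo-5-chloro-4-methylhexa-3,5-dienal | O=CC/C=C(C)/C(Cl)=C/Br | intermediate
9 | ethyl (2E,5E,7Z)-8-bromo-7-chloro-2,6-dimethylocta-2,5,7-trienoate | CCOC(=O)/C(C)=C/C/C=C(C)/C(Cl)=C/Br | intermediate
10 | (2E,5E,7Z)-8-bromo-7-chloro-2,6-dimethylocta-2,5,7-trien-1-ol | OC/C(C)=C/C/C=C(C)/C(Cl)=C/Br | intermediate
11 | [(2R,3R)-3-[(2E,4Z)-5-bromo-4-chloro-3-methylpenta-2,4-dien-1-yl]-2-methyloxiran-2-yl]methanol | OC[C@@]1(C)O[C@@H]1C/C=C(C)/C(Cl)=C/Br | intermediate
12 | (2S,3R)-3-[(2E,4Z)-5-bromo-4-chloro-3-methylpenta-2,4-dien-1-yl]-2-(chloromethyl)-2-methyloxirane | ClC[C@@]1(C)O[C@@H]1C/C=C(C)/C(Cl)=C/Br | intermediate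
13 | (2R,3R,5E,7Z)-2,8-dibromo-1,7-dichloro-2,6-dimethylocta-5,7-dien-3-ol | C[C@](Br)(CCl)[C@H](O)C/C=C(C)/C(Cl)=C/Br | intermediate
14 | (2R,3R)-3-bromo-1-[(2S,3R)-3-[(Z)-2-bromo-1-chloroethenyl]-3-methyloxiran-2-yl]-4-chloro-3-methylbutan-2-ol | C[C@](Br)(CCl)[C@H](O)C[C@@H]1O[C@@]1(C)/C(Cl)=C/Br | target

Total step count: 10. Longest linear sequence: 10 steps (from 1).

**Steps most likely to fail**

1. Step 9. Bromide may enter at the secondary carbon C6, remote from the electron-withdrawing chloromethyl group, instead of at tertiary C7, giving the regioisomeric bromohydrin. The fallback sets out from 12 and uses this bias. SN2-selective opening with Li2NiBr4 in THF at 0 °C should attack C6 with inversion and give (2R,3S,5E,7Z)-3,8-dibromo-1,7-dichloro-2,6-dimethylocta-5,7-dien-2-ol F1. Catalytic HClO4 in aqueous dioxane should then ionise the tertiary C7 hydroxyl with anchimeric help from the C6 bromine. The resulting configurationally defined C6–C7 bromonium ion should be reopened by water at C6, the carbon remote from CH2Cl. C6 is inverted twice and C7 once overall, and the route is rejoined at 13.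

2. Step 5. Dienal 8 may enolise toward C5, or the C3=C4 bond may migrate into conjugation, before the ylide reacts. The fallback sets out from 2 and performs the same bond construction on a less acidic aldehyde, before the halodiene exists. Dess–Martin oxidation of 2 gives (E)-4-iodopent-3-enal F2, trapped in the flask by ylide 7 to give ethyl (2E,5E)-6-iodo-2-methylhepta-2,5-dienoate F3. Sonogashira coupling with 3 then gives ethyl (2E,5E)-2,6-dimethyl-8-(trimethylsilyl)octa-2,5-dien-7-ynoate F4. NBS/AgNO3 converts this to ethyl (2E,5E)-8-bromo-2,6-dimethylocta-2,5-dien-7-ynoate F5, and Pd(OAc)2/LiCl/AcOH hydrochlorination rejoins the route at 9.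

3. Step 10. Oxygen delivery through the hindered C6 vanadate may be slow or poorly face-selective, and the Lewis-acidic metal may promote attack of the C6 hydroxyl on the new allylic oxirane. The fallback sets out from 13 and replaces substrate direction by reagent control. TESOTf/2,6-lutidine gives {[(2R,3R,5E,7Z)-2,8-dibromo-1,7-dichloro-2,6-dimethylocta-5,7-dien-3-yl]oxy}triethylsilane F6. Shi epoxidation uses the L-sorbose-derived enantiomer of the fructose ketone (Oxone, K2CO3 buffer, MeCN/DMM, 0 °C); by the spiro transition-state model this should give the (3R,4S) oxirane, triethyl{[(2R,3R)-3-bromo-1-[(2S,3R)-3-[(Z)-2-bromo-1-chloroethenyl]-3-methyloxiran-2-yl]-4-chloro-3-methylbutan-2-yl]oxy}silane F7. Pyridine-buffered HF·pyridine in THF at 0 °C then gives 14.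

**Further compounds**
F1 | step 9 | (2R,3S,5E,7Z)-3,8-dibromo-1,7-dichloro-2,6-dimethylocta-5,7-dien-2-ol | C[C@@](O)(CCl)[C@@H](Br)C/C=C(C)/C(Cl)=C/Br
F2 | step 5 | (E)-4-iodopent-3-enal | O=CC/C=C(C)/I
F3 | step 5 | ethyl (2E,5E)-6-iodo-2-methylhepta-2,5-dienoate | CCOC(=O)/C(C)=C/C/C=C(C)/I
F4 | step 5 | ethyl (2E,5E)-2,6-dimethyl-8-(trimethylsilyl)octa-2,5-dien-7-ynoate | CCOC(=O)/C(C)=C/C/C=C(C)/C#C[Si](C)(C)C
F5 | step 5 | ethyl (2E,5E)-8-bromo-2,6-dimethylocta-2,5-dien-7-ynoate | CCOC(=O)/C(C)=C/C/C=C(C)/C#CBr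
F6 | step 10 | {[(2R,3R,5E,7Z)-2,8-dibromo-1,7-dichloro-2,6-dimethylocta-5,7-dien-3-yl]oxy}triethylsilane | C[C@](Br)(CCl)[C@H](O[Si](CC)(CC)CC)C/C=C(C)/C(Cl)=C/Br
F7 | step 10 | triethyl{[(2R,3R)-3-bromo-1-[(2S,3R)-3-[(Z)-2-bromo-1-chloroethenyl]-3-methyloxiran-2-yl]-4-chloro-3-methylbutan-2-yl]oxy}silane | C[C@](Br)(CCl)[C@H](O[Si](CC)(CC)CC)C[C@@H]1O[C@@]1(C)/C(Cl)=C/Br
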